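**Assumption:** the target is taken as drawn, the free hydrogen sulfate; it is released from its pyridinium salt on a cation-exchange resin at 0 °C and is best stored as a salt.

## Retrosynthetic overview

1. Target 28 ⇐ O-sulfation of primary alcohol 26 ⇐ desilylation of bicyclic enone 25.
2. Ring B (formed last): 25 ⇐ intramolecular aldol condensation of 1,5-diketone 23 ⇐ Mukaiyama–Michael addition of silyl enol ether 21 to mesityl oxide.
3. Ring A stereocentres: ketone 19 ⇐ copper-catalysed asymmetric conjugate methylation of enone 17, then enolate methylation anti to the new methyl group.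
4. Ring A (formed first, from a benzene ring): 17 ⇐ Birch reductive alkylation of 2-methoxybenzoic acid with iodide 13, then hydrolysis and decarboxylation (the carboxyl group is a traceless activator).
5. Iodide 13 ⇐ copper-catalysed asymmetric conjugate addition of a 3-(furan-3-yl)propyl Grignard reagent to a 4-silyloxy-crotonate, which sets the side-chain centre.

## Route

Step 1
Reactants: 1 3-bromofuran; 2 oxetane
Product: 4 3-(furan-3-yl)propan-1-ol, via furan-3-yllithium 3 (not isolated)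
Conditions: n-BuLi, THF, −78 °C; then 2, BF3·OEt2, −78 °C; aq. NH4Cl
Reagents that add atoms: none
Why: Bromine–lithium exchange gives the 3-furyl anion, which opens BF3-activated oxetane by SN2 ring opening to give the three-carbon alcohol; no stereocentre is formed.

Step 2
Reactants: 4 3-(furan-3-yl)propan-1-ol
Product: 5 3-(3-bromopropyl)furan
Conditions: CBr4, PPh3, CH2Cl2, 0 °C
Reagents that add atoms: carbon tetrabromide, BrC(Br)(Br)Br
Why: Appel bromination converts the primary alcohol under neutral conditions that the furan tolerates.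

Step 3
Reactants: 6 prop-2-en-1-ol
Product: 7 (allyloxy)triisopropylsilane
Conditions: TIPSCl, imidazole, CH2Cl2, 23 °C
Reagents that add atoms: chlorotriisopropylsilane, CC(C)[Si](Cl)(C(C)C)C(C)C
Why: Silylation installs the one protecting group of the route, chosen because a primary TIPS ether survives dilute acid, TiCl4 at −78 °C and hydroxide.

Step 4
Reactants: 7 (allyloxy)triisopropylsilane; 8 methyl acrylate
Product: 9 methyl (E)-4-[(triisopropylsilyl)oxy]but-2-enoate
Conditions: second-generation Hoveyda–Grubbs catalyst (2 mol %), 8 (3 equiv), CH2Cl2, 40 °C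
Reagents that add atoms: none
Why: Olefin cross-metathesis of an allyl ether with an acrylate gives the (E)-enoate selectively and is driven by loss of ethene.

Step 5
Reactants: 5 3-(3-bromopropyl)furan; 9 methyl (E)-4-[(triisopropylsilyl)oxy]but-2-enoate
Product: 11 methyl (S)-6-(furan-3-yl)-3-{[(triisopropylsilyl)oxy]methyl}hexanoate, via Grignard reagent 10 (not isolated)
Conditions: Mg, Et2O; then 9, CuBr·SMe2 (5 mol %), (R)-1-[(S)-2-(diphenylphosphino)ferrocenyl]ethyldicyclohexylphosphine (6 mol %), t-BuOMe, −75 °C; aq. NH4Cl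
Reagents that add atoms: none
Why: Copper-catalysed asymmetric conjugate addition of a Grignard reagent to an (E)-enoate delivers the alkyl group to the Si face of C3 and sets the side-chain stereocentre as S (the ligand antipode is the one that gives Si-face delivery, to be confirmed on the first run).

Step 6
Reactants: 11 methyl (S)-6-(furan-3-yl)-3-{[(triisopropylsilyl)oxy]methyl}hexanoate
Product: 12 (S)-6-(furan-3-yl)-3-{[(triisopropylsilyl)oxy]methyl}hexan-1-ol
Conditions: LiAlH4, THF, 0 °C; aq. NaOH work-up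
Reagents that add atoms: none
Why: Hydride reduction of the ester leaves the silyl ether, the furan and the β-stereocentre untouched.

Step 7
Reactants: 12 (S)-6-(furan-3-yl)-3-{[(triisopropylsilyl)oxy]methyl}hexan-1-ol
Product: 13 (S)-{[5-(furan-3-yl)-2-(2-iodoethyl)pentyl]oxy}triisopropylsilane
Conditions: I2, PPh3, imidazole, CH2Cl2, 0 °C
Reagents that add atoms: iodine, II
Why: Appel iodination gives an unhindered primary iodide whose stereocentre is two carbons away and cannot be affected.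

Step 8
Reactants: 14 2-methoxybenzoic acid; 13 (S)-{[5-(furan-3-yl)-2-(2-iodoethyl)pentyl]oxy}triisopropylsilane
Product: 17 2-[(3S)-6-(furan-3-yl)-3-{[(triisopropylsilyl)oxy]methyl}hexyl]cyclohex-2-en-1-one, via Birch dienolate 15 (not isolated), via alkylated dienyl acid 16 (not isolated)
Conditions: 14 (1.5 equiv), Li (3 equiv per 14), t-BuOH, NH3(l)–THF, −78 °C until the blue colour just fades; then 13, −78 → −33 °C; NH3 off; 1 M HCl–THF, 45 °C
Reagents that add atoms: water, O
Why: Birch reduction of the benzoate gives a dienolate that is C-alkylated at the ipso carbon by the primary iodide (Birch reductive alkylation), and acid then hydrolyses the enol ether, decarboxylates the β-keto acid and moves the alkene into conjugation, so the benzene ring becomes ring A as a 2-alkylcyclohexenone; the iodide is added only after the dissolved metal is consumed, so the furan never meets solvated electrons.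

Step 9
Reactants: 17 2-[(3S)-6-(furan-3-yl)-3-{[(triisopropylsilyl)oxy]methyl}hexyl]cyclohex-2-en-1-one
Product: 19 (2R,3R)-2-[(3S)-6-(furan-3-yl)-3-{[(triisopropylsilyl)oxy]methyl}hexyl]-2,3-dimethylcyclohexan-1-one, via magnesium enolate 18 (not isolated)
Conditions: MeMgBr, Cu(OTf)2 (4 mol %), chiral hydroxyalkyl imidazolinium salt (NHC precursor, 5 mol %), Et2O, −20 °C; then MeI, DMPU, −20 → 23 °C
Reagents that add atoms: methylmagnesium bromide, C[Mg]Br; iodomethane, CI
Why: Copper–carbene-catalysed asymmetric conjugate addition puts the methyl group on the Re face of C3 (3R), and the magnesium enolate is then methylated anti to that methyl group (tandem conjugate addition–enolate alkylation), which sets the quaternary centre (2R) with the two methyl groups trans.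

Step 10
Reactants: 19 (2R,3R)-2-[(3S)-6-(furan-3-yl)-3-{[(triisopropylsilyl)oxy]methyl}hexyl]-2,3-dimethylcyclohexan-1-one
Product: 21 {[(5R,6R)-6-[(3S)-6-(furan-3-yl)-3-{[(triisopropylsilyl)oxy]methyl}hexyl]-5,6-dimethylcyclohex-1-en-1-yl]oxy}trimethylsilane, via lithium enolate 20 (not isolated)
Conditions: LDA, THF, −78 °C; TMSCl, −78 → 0 °C
Reagents that add atoms: chlorotrimethylsilane, C[Si](C)(C)Cl
Why: The ketone has α-hydrogens on one side only, so deprotonation and O-silylation give a single regiodefined silyl enol ether.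

Step 11
Reactants: 21 silyl enol ether; 22 4-methylpent-3-en-2-one (mesityl oxide)
Product: 23 (2R,3R,6S)-2-[(3S)-6-(furan-3-yl)-3-{[(triisopropylsilyl)oxy]methyl}hexyl]-2,3-dimethyl-6-(2-methyl-4-oxopentan-2-yl)cyclohexan-1-one
Conditions: 22 (1.5 equiv), TiCl4 (1.1 equiv), CH2Cl2, −78 °C; H2O quench
Reagents that add atoms: none
Why: Mukaiyama–Michael addition to TiCl4-activated mesityl oxide forms the bond to the gem-dimethyl carbon, and the electrophile should enter on the ring face opposite the cis-related C3 methyl group and C2 side chain, giving 6S; this preference is an estimate, not a certainty.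

Step 12
Reactants: 23 1,5-diketone
Product: 25 (4aS,7R,8R)-8-[(3S)-6-(furan-3-yl)-3-{[(triisopropylsilyl)oxy]methyl}hexyl]-4,4,7,8-tetramethyl-4,4a,5,6,7,8-hexahydronaphthalen-2(3H)-one, via ketol 24 (not isolated)
Conditions: KOH, MeOH, 50 °C, stopped at full conversion
Reagents that add atoms: none
Why: Intramolecular aldol condensation of the methyl ketone onto the ring ketone closes ring B as the enone, and the ring-fusion centre should survive because enolisation toward that hindered tertiary carbon is slow.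

Step 13
Reactants: 25 bicyclic enone TIPS ether
Product: 26 (4aS,7R,8R)-8-[(3S)-6-(furan-3-yl)-3-(hydroxymethyl)hexyl]-4,4,7,8-tetramethyl-4,4a,5,6,7,8-hexahydronaphthalen-2(3H)-one
Conditions: TBAF, AcOH (1 equiv), THF, 23 °C
Reagents that add atoms: none
Why: Buffered fluoride desilylation frees the primary alcohol without touching the enone or the furan.

Step 14
Reactants: 26 primary alcohol
Product: 28 (2S)-5-(furan-3-yl)-2-{2-[(1R,2R,4aS)-1,2,5,5-tetramethyl-7-oxo-1,2,3,4,4a,5,6,7-octahydronaphthalen-1-yl]ethyl}pentyl hydrogen sulfate, via pyridinium sulfate 27 (not isolated)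
Conditions: SO3·pyridine (1.5 equiv), pyridine, 0 °C; then Dowex 50W (H+ form), MeOH–H2O, 0 °C
Reagents that add atoms: sulfur trioxide–pyridine complex, [O-]S(=O)(=O)[n+]1ccccc1
Why: O-sulfation of the unhindered primary alcohol is much faster at 0 °C than C-sulfonation of the furan, and proton exchange gives the hydrogen sulfate as drawn.

## Compound list

1 | 3-bromofuran | Brc1ccoc1 | starting material
2 | oxetane | C1COC1 | starting material
3 | furan-3-yllithium | [Li]c1ccoc1 | intermediate (not isolated)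
4 | 3-(furan-3-yl)propan-1-ol | OCCCc1ccoc1 | intermediate
5 | 3-(3-bromopropyl)furan | BrCCCc1ccoc1 | intermediate
6 | prop-2-en-1-ol | C=CCO | starting material
7 | (allyloxy)triisopropylsilane | C=CCO[Si](C(C)C)(C(C)C)C(C)C | intermediate
8 | methyl acrylate | C=CC(=O)OC | starting material
9 | methyl (E)-4-[(triisopropylsilyl)oxy]but-2-enoate | COC(=O)/C=C/CO[Si](C(C)C)(C(C)C)C(C)C | intermediate
10 | [3-(furan-3-yl)propyl]magnesium bromide | Br[Mg]CCCc1ccoc1 | intermediate (not isolated)
11 | methyl (S)-6-(furan-3-yl)-3-{[(triisopropylsilyl)oxy]methyl}hexanoate | COC(=O)C[C@H](CCCc1ccoc1)CO[Si](C(C)C)(C(C)C)C(C)C | intermediate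
12 | (S)-6-(furan-3-yl)-3-{[(triisopropylsilyl)oxy]methyl}hexan-1-ol | OCC[C@H](CCCc1ccoc1)CO[Si](C(C)C)(C(C)C)C(C)C | intermediate
13 | (S)-{[5-(furan-3-yl)-2-(2-iodoethyl)pentyl]oxy}triisopropylsilane | ICC[C@H](CCCc1ccoc1)CO[Si](C(C)C)(C(C)C)C(C)C | intermediate
14 | 2-methoxybenzoic acid | COc1ccccc1C(=O)O | starting material
15 | dilithium (2-methoxycyclohexa-2,5-dien-1-ylidene)methanediolate | [Li+].[Li+].COC1=CCC=CC1=C([O-])[O-] | intermediate (not isolated)
16 | 1-[(3S)-6-(furan-3-yl)-3-{[(triisopropylsilyl)oxy]methyl}hexyl]-2-methoxycyclohexa-2,5-diene-1-carboxylic acid (both C1 epimers; lithium salt in the flask) | COC1=CCC=CC1(CC[C@H](CCCc1ccoc1)CO[Si](C(C)C)(C(C)C)C(C)C)C(=O)O | intermediate (not isolated)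
17 | 2-[(3S)-6-(furan-3-yl)-3-{[(triisopropylsilyl)oxy]methyl}hexyl]cyclohex-2-en-1-one | O=C1CCCC=C1CC[C@H](CCCc1ccoc1)CO[Si](C(C)C)(C(C)C)C(C)C | intermediate
18 | bromomagnesium (3R)-2-[(3S)-6-(furan-3-yl)-3-{[(triisopropylsilyl)oxy]methyl}hexyl]-3-methylcyclohex-1-en-1-olate | C[C@@H]1CCCC(O[Mg]Br)=C1CC[C@H](CCCc1ccoc1)CO[Si](C(C)C)(C(C)C)C(C)C | intermediate (not isolated)
19 | (2R,3R)-2-[(3S)-6-(furan-3-yl)-3-{[(triisopropylsilyl)oxy]methyl}hexyl]-2,3-dimethylcyclohexan-1-one | C[C@@H]1CCCC(=O)[C@]1(C)CC[C@H](CCCc1ccoc1)CO[Si](C(C)C)(C(C)C)C(C)C | intermediate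
20 | lithium (5R,6R)-6-[(3S)-6-(furan-3-yl)-3-{[(triisopropylsilyl)oxy]methyl}hexyl]-5,6-dimethylcyclohex-1-en-1-olate | C[C@@H]1CCC=C(O[Li])[C@]1(C)CC[C@H](CCCc1ccoc1)CO[Si](C(C)C)(C(C)C)C(C)C | intermediate (not isolated)
21 | {[(5R,6R)-6-[(3S)-6-(furan-3-yl)-3-{[(triisopropylsilyl)oxy]methyl}hexyl]-5,6-dimethylcyclohex-1-en-1-yl]oxy}trimethylsilane | C[C@@H]1CCC=C(O[Si](C)(C)C)[C@]1(C)CC[C@H](CCCc1ccoc1)CO[Si](C(C)C)(C(C)C)C(C)C | intermediate
22 | 4-methylpent-3-en-2-one | CC(=O)C=C(C)C | starting material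
23 | (2R,3R,6S)-2-[(3S)-6-(furan-3-yl)-3-{[(triisopropylsilyl)oxy]methyl}hexyl]-2,3-dimethyl-6-(2-methyl-4-oxopentan-2-yl)cyclohexan-1-one | C[C@@H]1CC[C@@H](C(C)(C)CC(C)=O)C(=O)[C@]1(C)CC[C@H](CCCc1ccoc1)CO[Si](C(C)C)(C(C)C)C(C)C | intermediate
24 | (4aS,7R,8R)-8-[(3S)-6-(furan-3-yl)-3-{[(triisopropylsilyl)oxy]methyl}hexyl]-8a-hydroxy-4,4,7,8-tetramethyloctahydronaphthalen-2(1H)-one (configuration at C8a not assigned) | C[C@@H]1CC[C@@H]2C(O)(CC(=O)CC2(C)C)[C@]1(C)CC[C@H](CCCc1ccoc1)CO[Si](C(C)C)(C(C)C)C(C)C | intermediate (not isolated)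
25 | (4aS,7R,8R)-8-[(3S)-6-(furan-3-yl)-3-{[(triisopropylsilyl)oxy]methyl}hexyl]-4,4,7,8-tetramethyl-4,4a,5,6,7,8-hexahydronaphthalen-2(3H)-one | C[C@@H]1CC[C@@H]2C(=CC(=O)CC2(C)C)[C@]1(C)CC[C@H](CCCc1ccoc1)CO[Si](C(C)C)(C(C)C)C(C)C | intermediate
26 | (4aS,7R,8R)-8-[(3S)-6-(furan-3-yl)-3-(hydroxymethyl)hexyl]-4,4,7,8-tetramethyl-4,4a,5,6,7,8-hexahydronaphthalen-2(3H)-one | C[C@@H]1CC[C@@H]2C(=CC(=O)CC2(C)C)[C@]1(C)CC[C@H](CCCc1ccoc1)CO | intermediate
27 | pyridinium (2S)-5-(furan-3-yl)-2-{2-[(1R,2R,4aS)-1,2,5,5-tetramethyl-7-oxo-1,2,3,4,4a,5,6,7-octahydronaphthalen-1-yl]ethyl}pentyl sulfate | C[C@@H]1CC[C@@H]2C(=CC(=O)CC2(C)C)[C@]1(C)CC[C@H](CCCc1ccoc1)COS(=O)(=O)[O-].c1cc[nH+]cc1 | intermediate (not isolated)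
28 | (2S)-5-(furan-3-yl)-2-{2-[(1R,2R,4aS)-1,2,5,5-tetramethyl-7-oxo-1,2,3,4,4a,5,6,7-octahydronaphthalen-1-yl]ethyl}pentyl hydrogen sulfate | C[C@@H]1CC[C@@H]2C(=CC(=O)CC2(C)C)[C@]1(C)CC[C@H](CCCc1ccoc1)COS(=O)(=O)O | target

## Step count and risks

Total step count: 14. Longest linear sequence: 12 steps (1, 2, 5–14; the branch 3, 4, 5–14 is equally long).

The three steps most likely to fail:

**Step 8 (dearomatising fragment coupling).** The dienolate may alkylate poorly with a long, functionalised iodide, and the acid needed for hydrolysis and decarboxylation may damage the furan. The fallback sets out from 13 and comes back at 17; it separates C–C bond formation from the dearomatisation and needs no decarboxylation. 1,3-Dimethoxybenzene is lithiated between the two methoxy groups (n-BuLi, THF, 0 °C) and alkylated with 13 to give 2-[(3S)-6-(furan-3-yl)-3-{[(triisopropylsilyl)oxy]methyl}hexyl]-1,3-dimethoxybenzene F1. Birch reduction (Li, NH3, t-BuOH, −78 °C) gives 6-[(3S)-6-(furan-3-yl)-3-{[(triisopropylsilyl)oxy]methyl}hexyl]-1,5-dimethoxycyclohexa-1,4-diene F2. Brief treatment with aqueous oxalic acid hydrolyses one enol ether and conjugates the other, giving 2-[(3S)-6-(furan-3-yl)-3-{[(triisopropylsilyl)oxy]methyl}hexyl]-3-methoxycyclohex-2-en-1-one F3. Reduction of the vinylogous ester carbonyl with DIBAL-H followed by dilute acid (reduction with carbonyl transposition) then gives 17. In this variant the furan does meet solvated electrons; unactivated alkylfurans are expected to survive.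

**Step 9 (asymmetric conjugate methylation and enolate methylation).** MeMgBr is the least reactive Grignard reagent in copper-catalysed additions to α-substituted enones, so conversion or enantioselectivity may be poor. The fallback sets out from 17 and comes back at 19. Oxazaborolidine-catalysed borane reduction (the catalyst antipode that gives the 1S alcohol, BH3·SMe2) gives (1S)-2-[(3S)-6-(furan-3-yl)-3-{[(triisopropylsilyl)oxy]methyl}hexyl]cyclohex-2-en-1-ol F4. Hydroxyl-directed Simmons–Smith cyclopropanation (Et2Zn, CH2I2) places the methylene on the face of the hydroxyl group and gives (1R,2S,6S)-1-[(3S)-6-(furan-3-yl)-3-{[(triisopropylsilyl)oxy]methyl}hexyl]bicyclo[4.1.0]heptan-2-ol F5. Dess–Martin oxidation gives (1R,6S)-1-[(3S)-6-(furan-3-yl)-3-{[(triisopropylsilyl)oxy]methyl}hexyl]bicyclo[4.1.0]heptan-2-one F6. Li/NH3 cleaves the exocyclic cyclopropane bond that overlaps with the carbonyl group; the methylene becomes the C3 methyl group and the enolate sits at C2, and MeI then enters anti to that methyl group to give 19.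

**Step 11 (Mukaiyama–Michael addition).** A quaternary carbon is formed next to a hindered enol ether, TiCl4-activated mesityl oxide may alkylate the furan, and the facial selectivity at C6 rests on a steric estimate. If a C6 epimer forms it is separated; it can be recycled by base equilibration, since that centre is epimerisable. The fallback sets out from 21 and comes back at 25; it uses a far more electrophilic acceptor under mild catalysis and closes ring B by an enol lactone–Grignard annulation. Addition of 21 to commercial 2,2-dimethyl-5-(propan-2-ylidene)-1,3-dioxane-4,6-dione (Sc(OTf)3, 5 mol %, CH2Cl2, −40 °C) gives 5-{2-[(1S,3R,4R)-3-[(3S)-6-(furan-3-yl)-3-{[(triisopropylsilyl)oxy]methyl}hexyl]-3,4-dimethyl-2-oxocyclohexyl]propan-2-yl}-2,2-dimethyl-1,3-dioxane-4,6-dione F7. Heating in wet pyridine gives 3-[(1S,3R,4R)-3-[(3S)-6-(furan-3-yl)-3-{[(triisopropylsilyl)oxy]methyl}hexyl]-3,4-dimethyl-2-oxocyclohexyl]-3-methylbutanoic acid F8. Ac2O with NaOAc closes the enol lactone (7R,8R)-8-[(3S)-6-(furan-3-yl)-3-{[(triisopropylsilyl)oxy]methyl}hexyl]-4,4,7,8-tetramethyl-3,4,5,6,7,8-hexahydro-2H-chromen-2-one F9. MeMgBr (Et2O, −40 °C) followed by aqueous KOH gives the methyl ketone and ring enolate and then the aldol condensation product 25; here the ring-fusion centre is set by protonation and the epimers may need separation.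

## Further compounds

F1 | step 8 | 2-[(3S)-6-(furan-3-yl)-3-{[(triisopropylsilyl)oxy]methyl}hexyl]-1,3-dimethoxybenzene | COc1cccc(OC)c1CC[C@H](CCCc1ccoc1)CO[Si](C(C)C)(C(C)C)C(C)C
F2 | step 8 | 6-[(3S)-6-(furan-3-yl)-3-{[(triisopropylsilyl)oxy]methyl}hexyl]-1,5-dimethoxycyclohexa-1,4-diene | COC1=CCC=C(OC)C1CC[C@H](CCCc1ccoc1)CO[Si](C(C)C)(C(C)C)C(C)C
F3 | step 8 | 2-[(3S)-6-(furan-3-yl)-3-{[(triisopropylsilyl)oxy]methyl}hexyl]-3-methoxycyclohex-2-en-1-one | COC1=C(CC[C@H](CCCc2ccoc2)CO[Si](C(C)C)(C(C)C)C(C)C)C(=O)CCC1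
F4 | step 9 | (1S)-2-[(3S)-6-(furan-3-yl)-3-{[(triisopropylsilyl)oxy]methyl}hexyl]cyclohex-2-en-1-ol | O[C@H]1CCCC=C1CC[C@H](CCCc1ccoc1)CO[Si](C(C)C)(C(C)C)C(C)C
F5 | step 9 | (1R,2S,6S)-1-[(3S)-6-(furan-3-yl)-3-{[(triisopropylsilyl)oxy]methyl}hexyl]bicyclo[4.1.0]heptan-2-ol | O[C@H]1CCC[C@H]2C[C@@]12CC[C@H](CCCc1ccoc1)CO[Si](C(C)C)(C(C)C)C(C)C
F6 | step 9 | (1R,6S)-1-[(3S)-6-(furan-3-yl)-3-{[(triisopropylsilyl)oxy]methyl}hexyl]bicyclo[4.1.0]heptan-2-one | O=C1CCC[C@H]2C[C@@]12CC[C@H](CCCc1ccoc1)CO[Si](C(C)C)(C(C)C)C(C)C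
F7 | step 11 | 5-{2-[(1S,3R,4R)-3-[(3S)-6-(furan-3-yl)-3-{[(triisopropylsilyl)oxy]methyl}hexyl]-3,4-dimethyl-2-oxocyclohexyl]propan-2-yl}-2,2-dimethyl-1,3-dioxane-4,6-dione | C[C@@H]1CC[C@@H](C(C)(C)C2C(=O)OC(C)(C)OC2=O)C(=O)[C@]1(C)CC[C@H](CCCc1ccoc1)CO[Si](C(C)C)(C(C)C)C(C)C
F8 | step 11 | 3-[(1S,3R,4R)-3-[(3S)-6-(furan-3-yl)-3-{[(triisopropylsilyl)oxy]methyl}hexyl]-3,4-dimethyl-2-oxocyclohexyl]-3-methylbutanoic acid | C[C@@H]1CC[C@@H](C(C)(C)CC(=O)O)C(=O)[C@]1(C)CC[C@H](CCCc1ccoc1)CO[Si](C(C)C)(C(C)C)C(C)C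
F9 | step 11 | (7R,8R)-8-[(3S)-6-(furan-3-yl)-3-{[(triisopropylsilyl)oxy]methyl}hexyl]-4,4,7,8-tetramethyl-3,4,5,6,7,8-hexahydro-2H-chromen-2-one | C[C@@H]1CCC2=C(OC(=O)CC2(C)C)[C@]1(C)CC[C@H](CCCc1ccoc1)CO[Si](C(C)C)(C(C)C)C(C)C
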